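The numbers in the tables come from a simulation for substances that don't exist; scatter was added.

Slowness was what I distrusted first: the flat tail of the cold birch run, at −25 °C, could mean a finished flask or a crawling one.

| flask | substrate | reagent | capture agent | temperature | remark | time |
|---|---|---|---|---|---|---|
| birch | 0.96 M | 1.44 M | 0.40 M | −25 °C | run made earlier |  |
| alder | 0.96 M | 1.44 M | 1.3 M | −14 °C | run made earlier |  |
| Monday's | 0.96 M | 1.44 M | 0.288 M | −20 °C |  | 2.5 h |
| Friday's | 0.96 M | 1.44 M | 0.800 M | −20 °C |  | 8.0 h |

- birch (time / min: product / %): 15.0: 5.2; 30.0: 8.2; 50.0: 11.2; 60.0: 12.9; 80.0: 12.9; 90.0: 14.1; 120: 14.1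
- alder (time / min: product / %): 6.00: 6.2; 15.0: 11.5; 30.0: 13.3; 50.0: 16.5; 60.0: 16.0; 80.0: 17.1; 120: 17.1

(standard deviation of a reading: 0.5 percentage points)

1. the flask that ends with the higher amount of product, in percent of the substrate charged, or "neither" when 2 percentage points or less lies between them (Monday's / Friday's / neither)
2. final product, as a percentage of the substrate charged, in Monday's
3. final product, as a percentage of the substrate charged, in Friday's

In the listed steps, product came straight from substrate and reagent, with no step back to it from any intermediate. So I read 17.1 % from the flat end of the alder run and took it to hold at −20 °C. I called this the product share, the fraction of reacted substrate that becomes product (the selectivity). It gave an estimated ceiling for both flasks, a single reading good to 0.5 percentage points. My estimated floor was birch's last reading, 14.1 %, since birch was colder and stopped sooner than Monday's or Friday's.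

To tighten this I integrated the rate, which goes as substrate times reagent. The four flasks share 0.96 M of substrate and 1.44 M of reagent, so the logarithm of reagent over substrate, counted from its start, climbs straight in time; I called the slope the pace. Divided by the product share, birch's reading at 30.0 min came to 48.0 % converted, a pace of 0.536 h⁻¹. Divided in the same way, alder's reading at 6.00 min came to 36.3 %, a pace of 1.74 h⁻¹. Interpolating the logarithm by degrees gave 0.914 h⁻¹ at −20 °C. My reckoning was therefore 16.5 % for Monday's and 17.1 % for Friday's, a gap within 2 points.

The forecast said neither, with 16 % (14.8 % to 17.2 %) for Monday's and 16.3 % (15.1 % to 17.5 %) for Friday's. Both centres lay inside my bracket and below my figures. Its ground was: “The capture agent acts downstream of that branch, so it should not change the product yield.”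

The flasks gave 16.7 % for Monday's and 17.3 % for Friday's, so neither.

    substrate + reagent → product (k = 0.343 M⁻¹ h⁻¹, Ea = 59.0 kJ mol⁻¹)
    substrate + reagent → intermediate A (k = 1.58 M⁻¹ h⁻¹, Ea = 58.0 kJ mol⁻¹)
    substrate + reagent → intermediate B (k = 0.0573 M⁻¹ h⁻¹, Ea = 56.0 kJ mol⁻¹)
    intermediate B ⇌ intermediate C (K = 0.933, k = 0.101 h⁻¹, Ea = 88.0 kJ mol⁻¹, ΔH = −11.0 kJ mol⁻¹)
    intermediate B ⇌ intermediate A (K = 2.90, k = 0.0612 h⁻¹, Ea = 85.0 kJ mol⁻¹, ΔH = 2.00 kJ mol⁻¹)
    intermediate C ⇌ intermediate A (k = 0.604 h⁻¹, Ea = 72.0 kJ mol⁻¹)
    capture agent + intermediate C → trapped intermediate (k = 0.108 M⁻¹ h⁻¹, Ea = 60.0 kJ mol⁻¹)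
    (constants at −20 °C)

Friday's stood 0.20 points above my ceiling, and the alder reading behind that ceiling carried 0.5 points. Monday's had converted 96.7 % of its substrate, and the product share of that is 16.5 %, against its 16.7 %. A flask like Monday's but with 2.4 M of substrate had reagent as its limiting reagent, down to 0.347 % of its charge, with 40.2 % of the substrate left. The product share of the 59.8 % that reacted is 10.2 %, and that flask ended at 10.4 %.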